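**Strategy.** Guaiane numbering is used: ring A is the cyclopentenone (C1–C5; C3=O, C4=C5, methyl on C4), ring B the seven-membered ring (C1, C5–C10). This enone, fused to ring B through C5 and the sp3 carbon C1 next to the methyl-bearing C10, is the signature of the photochemical cross-conjugated dienone rearrangement. In one operation it joins C1 to C5 and cuts C5–C10 of a 4,10-dimethyl-1,4-dien-3-one decalin, so C1 is inserted into six-membered ring B and ring A contracts to the enone. The precursor, decalin dienone 12, carries the C7/C8 diol, set from a quaternary C10 that is given up afterwards.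

Key step: step 6

Remark: the sense of induction in step 1 is taken from the 2-methylcyclohexanone/methyl vinyl ketone case ((S)-amine gives the (R)-octalone series). If it is opposite here, the enantiomeric amine is used.

**Step 1**
Reactants: 1 7-methyl-1,4-dioxaspiro[4.5]decan-8-one (racemic); 2 (R)-1-phenylethylamine; 3 ethyl vinyl ketone
Product: 6 (R)-7-methyl-7-(3-oxopentyl)-1,4-dioxaspiro[4.5]decan-8-one, via ketimine 4 (not isolated), via Michael-adduct ketimine 5 (not isolated)
Conditions: 2, toluene, reflux, Dean–Stark; 3, THF, 40 °C, 4 d; 20% aq. AcOH, rt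
Reagents that add atoms: ethyl vinyl ketone CCC(=O)C=C; water O
Why: Deracemising Michael addition of a chiral imine: the more substituted secondary enamine tautomer of 4 should add to 3 through a compact aza-ene-type transition state on the face away from the phenyl group, setting the quaternary carbon (future C10) as R whatever the configuration of 1, and mild acid hydrolysis frees the ketone while the dioxolane survives.

**Step 2**
Reactants: 6 (R)-7-methyl-7-(3-oxopentyl)-1,4-dioxaspiro[4.5]decan-8-one
Product: 7 (8a'R)-5',8a'-dimethyl-3',4',8',8a'-tetrahydro-1'H-spiro[[1,3]dioxolane-2,2'-naphthalen]-6'(7'H)-one (enone ketal)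
Conditions: NaOMe, MeOH, 60 °C
Reagents that add atoms: none
Why: Intramolecular aldol condensation (second half of a Robinson annulation) of the 1,5-diketone should close ring A as the 4-methyl-4-en-3-one; the quaternary centre cannot enolise and is kept.

**Step 3**
Reactants: 7 enone ketal
Product: 9 (S)-1,4a-dimethyl-4a,5,7,8-tetrahydronaphthalene-2,6-dione (dienone-dione), via dienone ketal 8 (not isolated)
Conditions: DDQ, dioxane, reflux; then 1 M HCl, THF, rt
Reagents that add atoms: water O
Why: DDQ dehydrogenation of a 4-en-3-one under neutral conditions proceeds through the 2,4-dienol and should give the cross-conjugated 1,4-dien-3-one, and aqueous acid then hydrolyses the dioxolane to the C8 ketone without touching the dienone.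

**Step 4**
Reactants: 9 dienone-dione; 10 acetone
Product: 11 (4aS,7R)-7-(2-hydroxypropan-2-yl)-1,4a-dimethyl-4a,5,7,8-tetrahydronaphthalene-2,6-dione
Conditions: LiN(iPr)2 (LDA), THF, −78 °C; ZnCl2, −78 to −20 °C; acetone, −20 to 0 °C; aq. NH4Cl
Reagents that add atoms: acetone CC(C)=O
Why: Aldol addition under zinc-chelate (thermodynamic) control: LDA removes a C7 proton (C9 is neopentylic and ring A has no α'-hydrogen), and the reversible addition of the zinc enolate to acetone should settle on the chelated aldolate with the side chain equatorial, that is cis to the axial C10 methyl, which sets C7 as R.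

**Step 5**
Reactants: 11 β-hydroxy ketone
Product: 12 (4aS,6R,7S)-6-hydroxy-7-(2-hydroxypropan-2-yl)-1,4a-dimethyl-5,6,7,8-tetrahydronaphthalen-2(4aH)-one (decalin dienone diol)
Conditions: NaBH4, MeOH/CH2Cl2, −30 °C
Reagents that add atoms: none
Why: Borohydride reduction of the saturated ketone (the cross-conjugated dienone is far less electrophilic): hydride should enter from the face opposite the syn-axial C10 methyl and give the axial 8-alcohol, cis to the C7 side chain (C8 = R).

**Step 6**
Reactants: 12 decalin dienone diol
Product: 13 (1R,7S,8R,10R)-10-acetoxy-8,11-dihydroxyguai-4-en-3-one (1α-H, 10α-acetoxy, 10β-methyl)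
Conditions: hν (450 W medium-pressure Hg lamp, Pyrex), glacial AcOH, N2, 20 °C
Reagents that add atoms: acetic acid CC(=O)O
Why: Photochemical cross-conjugated dienone rearrangement of the santonin type: the excited 1,4-dien-3-one bonds C1 to C5 to give a zwitterion containing the cyclopropane C1–C5–C10, acetic acid protonates the oxygen, the cyclopropylcarbinyl cation opens by cleavage of C5–C10, and acetic acid captures the tertiary C10 cation. The closest known reaction is the conversion of 4-methyl-1,4-dien-3-one decalins into 10-oxygenated 3-oxoguai-4-enes in acetic acid. Ring A is closed by β,β'-bonding across the dienone (a 4π electrocyclic closure that first forms the three-membered ring), and ring B grows from six to seven atoms because C1 comes to lie between C5 and C10. C1 is set by transfer from the quaternary C10 (H1 ends on the face opposite the C10 methyl), the acetate enters C10 anti to the departing C5, and C7 and C8 are untouched. The step needs the 5/7 pathway to win over the spiro and lumiketone pathways, which the C4 methyl secures by stabilising positive charge at C4, and it needs the hydroxyls not to intercept the cation, which is secured because both lie on the face opposite to nucleophilic attack.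

**Step 7**
Reactants: 13 10-acetate
Product: 14 (7S,8R)-8,11-dihydroxyguaia-1(10),4-dien-3-one
Conditions: DBU, toluene, 80 °C
Reagents that add atoms: none
Why: Vinylogous E1cB elimination: DBU removes the γ-proton at C1 and the dienolate expels the C10 acetate to give the linear dienone; the transient centres C1 and C10 are erased on purpose, and the free hydroxyls are poor leaving groups, so C8 is safe.

**Step 8**
Reactants: 14 dienone diol
Product: 15 (7S,8R)-11-hydroxy-8-propanoyloxyguaia-1(10),4-dien-3-one
Conditions: (EtCO)2O, pyridine, DMAP (cat.), CH2Cl2, 0 °C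
Reagents that add atoms: propionic anhydride CCC(=O)OC(=O)CC
Why: DMAP-catalysed acylation should discriminate the secondary C8 hydroxyl from the hindered tertiary C11 hydroxyl, and the weak amine bases should not trigger elimination of the new ester through C9.

**Step 9**
Reactants: 15 mono-propionate
Product: 16 (7S,8R)-11-acetoxy-8-propanoyloxyguaia-1(10),4-dien-3-one
Conditions: Ac2O, Sc(OTf)3 (2 mol %), MeCN, −20 °C
Reagents that add atoms: acetic anhydride CC(=O)OC(C)=O
Why: Sc(OTf)3-catalysed acetylation with acetic anhydride esterifies tertiary alcohols at low temperature and avoids the stronger bases that could eliminate the C8 propionate of the dienone.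

**Step 10**
Reactants: 16 dienone diester
Product: 18 (1R,7S,8R,10S)-11-acetoxy-8-propanoyloxyguai-4-en-3-one (target), via C1 epimer 17 (not isolated)
Conditions: H2 (3 atm), Pd/C, EtOAc, rt; filter; DBU, toluene, 60 °C
Reagents that add atoms: none
Why: Heterogeneous hydrogenation should saturate the γ,δ-bond C1=C10 from the α-face, opposite the C8 propanoyloxy group and the C7 side chain, which sets C10 (methyl β, S) and leaves the tetrasubstituted C4=C5 enone; DBU then equilibrates the γ-carbon C1 through the dienolate to the epimer with C2 and the C10 methyl trans (C1 = R), expected to be the more stable one and the target.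

**Compound list**

1 | 7-methyl-1,4-dioxaspiro[4.5]decan-8-one (racemic) | CC1CC2(CCC1=O)OCCO2 | starting material
2 | (R)-1-phenylethylamine | C[C@@H](N)c1ccccc1 | starting material
3 | ethyl vinyl ketone (pent-1-en-3-one) | CCC(=O)C=C | starting material
4 | N-[(R)-1-phenylethyl] ketimine of 1 | CC1CC2(CCC1=N[C@H](C)c1ccccc1)OCCO2 | intermediate
5 | Michael-adduct ketimine (R at the new quaternary carbon) | CCC(=O)CC[C@]1(C)CC2(CCC1=N[C@H](C)c1ccccc1)OCCO2 | intermediate
6 | (R)-7-methyl-7-(3-oxopentyl)-1,4-dioxaspiro[4.5]decan-8-one | CCC(=O)CC[C@]1(C)CC2(CCC1=O)OCCO2 | intermediate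
7 | (8a'R)-5',8a'-dimethyl-3',4',8',8a'-tetrahydro-1'H-spiro[[1,3]dioxolane-2,2'-naphthalen]-6'(7'H)-one | CC1=C2CCC3(OCCO3)C[C@@]2(C)CCC1=O | intermediate
8 | (8a'S)-5',8a'-dimethyl-3',4'-dihydro-1'H-spiro[[1,3]dioxolane-2,2'-naphthalen]-6'(8a'H)-one (dienone ketal) | CC1=C2CCC3(OCCO3)C[C@@]2(C)C=CC1=O | intermediate
9 | (S)-1,4a-dimethyl-4a,5,7,8-tetrahydronaphthalene-2,6-dione | CC1=C2CCC(=O)C[C@@]2(C)C=CC1=O | intermediate
10 | acetone | CC(C)=O | starting material
11 | (4aS,7R)-7-(2-hydroxypropan-2-yl)-1,4a-dimethyl-4a,5,7,8-tetrahydronaphthalene-2,6-dione | CC1=C2C[C@H](C(C)(C)O)C(=O)C[C@@]2(C)C=CC1=O | intermediate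
12 | (4aS,6R,7S)-6-hydroxy-7-(2-hydroxypropan-2-yl)-1,4a-dimethyl-5,6,7,8-tetrahydronaphthalen-2(4aH)-one | CC1=C2C[C@H](C(C)(C)O)[C@H](O)C[C@@]2(C)C=CC1=O | intermediate
13 | (1R,7S,8R,10R)-10-acetoxy-8,11-dihydroxyguai-4-en-3-one | O[C@@H]1C[C@@](C)(OC(C)=O)[C@@H]2CC(=O)C(C)=C2C[C@@H]1C(C)(C)O | intermediate
14 | (7S,8R)-8,11-dihydroxyguaia-1(10),4-dien-3-one | O[C@@H]1CC(C)=C2CC(=O)C(C)=C2C[C@@H]1C(C)(C)O | intermediate
15 | (7S,8R)-11-hydroxy-8-propanoyloxyguaia-1(10),4-dien-3-one | CCC(=O)O[C@@H]1CC(C)=C2CC(=O)C(C)=C2C[C@@H]1C(C)(C)O | intermediate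
16 | (7S,8R)-11-acetoxy-8-propanoyloxyguaia-1(10),4-dien-3-one | CCC(=O)O[C@@H]1CC(C)=C2CC(=O)C(C)=C2C[C@@H]1C(C)(C)OC(C)=O | intermediate
17 | (1S,7S,8R,10S)-11-acetoxy-8-propanoyloxyguai-4-en-3-one (C1 epimer of the target) | CCC(=O)O[C@@H]1C[C@H](C)[C@@H]2CC(=O)C(C)=C2C[C@@H]1C(C)(C)OC(C)=O | intermediate
18 | (1R,7S,8R,10S)-11-acetoxy-8-propanoyloxyguai-4-en-3-one, i.e. [(5S,6R,8S,8aR)-5-(2-acetoxypropan-2-yl)-3,8-dimethyl-2-oxo-1,2,4,5,6,7,8,8a-octahydroazulen-6-yl] propanoate | CCC(=O)O[C@@H]1C[C@H](C)[C@H]2CC(=O)C(C)=C2C[C@@H]1C(C)(C)OC(C)=O | target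

**Total step count:** 10. **Longest linear sequence:** 10 steps (from 1).

**Steps most likely to fail**

Step 4. Under the reversible zinc-aldolate conditions, proton transfer may move the enolate to C9 or to the C6 trienolate. Retro-aldol may erode conversion on work-up, or equilibration may stay incomplete and leave the axial C7 epimer. The fallback sets out from 9 and comes back at 11, fixing C7 by protonation instead of aldolate equilibration. A kinetic lithium aldol (LDA, acetone, −78 °C, cold AcOH quench) should give mainly the axial aldol epimer F1. The crude aldol is dehydrated (MsCl, Et3N, then DBU) to the isopropylidene ketone F2. H2O2/NaOH epoxidises the alkylidene ketone, which reacts much faster than the cross-conjugated dienone, to the spiro-epoxy ketone F3. Na[PhSeB(OEt)3] (from (PhSe)2 and NaBH4, EtOH, AcOH) opens the epoxide reductively at C7, and protonation from the face away from the angular methyl puts the side chain equatorial, giving 11.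

Step 6. The excited dienone and the C10 cation may partition to lumiketone, spiro ketone or alkene products, and the product enone may photolyse further. With the free diol this may give poor mass balance. The fallback sets out from 12 and comes back at 17. The hydroxyls are masked first as the final esters: (EtCO)2O, pyridine, DMAP gives the decalin 8-propionate F4, and Ac2O, Sc(OTf)3 gives the decalin diester F5. Irradiation of F5 in 45% aqueous AcOH should give the C10 tertiary alcohol F6. Methyl chlorooxoacetate with DMAP gives the tertiary methyl oxalate F7. Barton–McCombie-type reduction (Bu3SnH, AIBN, toluene, 110 °C) removes the oxygen with net retention: the C10 radical should take hydrogen from the α-face, away from C2, the C8 ester and the C7 side chain. This gives 17, which is equilibrated with DBU as in step 10. The route then needs no linear dienone.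

Step 10. Hydrogenation of the tetrasubstituted C1=C10 bond may show poor facial or chemoselectivity (over-reduction of C4=C5), or the C1 equilibrium may be less favourable than expected. The fallback sets out from 14 and comes back at 18. A Birch-type 1,6-reduction of the ester-free dienone diol (Li, NH3/THF, t-BuOH, −78 °C; NH4Cl; then NaOMe, MeOH) protonates C10 from the less hindered face and brings the enone back into conjugation with C1 equilibrated, giving the guaienone diol F8. Propionylation ((EtCO)2O, pyridine, DMAP) gives the 8-propionate F9. Acetylation of the tertiary alcohol (Ac2O, DMAP, Et3N, 40 °C, now with no base-sensitive dienone present) gives 18.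

**Further compounds**

F1 | step 4 | (4aS,7S)-7-(2-hydroxypropan-2-yl)-1,4a-dimethyl-4a,5,7,8-tetrahydronaphthalene-2,6-dione (axial aldol epimer) | CC1=C2C[C@@H](C(C)(C)O)C(=O)C[C@@]2(C)C=CC1=O
F2 | step 4 | (S)-1,4a-dimethyl-7-(propan-2-ylidene)-4a,5,7,8-tetrahydronaphthalene-2,6-dione | CC1=C2CC(=C(C)C)C(=O)C[C@@]2(C)C=CC1=O
F3 | step 4 | spiro-epoxy ketone of F2 (7,11-epoxide, either C7 epimer) | CC1=C2CC3(OC3(C)C)C(=O)C[C@@]2(C)C=CC1=O
F4 | step 6 | (4aS,6R,7S)-7-(2-hydroxypropan-2-yl)-1,4a-dimethyl-2-oxo-2,4a,5,6,7,8-hexahydronaphthalen-6-yl propanoate | CC1=C2C[C@H](C(C)(C)O)[C@H](OC(=O)CC)C[C@@]2(C)C=CC1=O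
F5 | step 6 | (4aS,6R,7S)-7-(2-acetoxypropan-2-yl)-1,4a-dimethyl-2-oxo-2,4a,5,6,7,8-hexahydronaphthalen-6-yl propanoate | CC1=C2C[C@H](C(C)(C)OC(C)=O)[C@H](OC(=O)CC)C[C@@]2(C)C=CC1=O
F6 | step 6 | (1R,7S,8R,10R)-11-acetoxy-10-hydroxy-8-propanoyloxyguai-4-en-3-one | CCC(=O)O[C@@H]1C[C@@](C)(O)[C@@H]2CC(=O)C(C)=C2C[C@@H]1C(C)(C)OC(C)=O
F7 | step 6 | methyl oxalate of F6 at the C10 oxygen | CCC(=O)O[C@@H]1C[C@@](C)(OC(=O)C(=O)OC)[C@@H]2CC(=O)C(C)=C2C[C@@H]1C(C)(C)OC(C)=O
F8 | step 10 | (1R,7S,8R,10S)-8,11-dihydroxyguai-4-en-3-one | O[C@@H]1C[C@H](C)[C@H]2CC(=O)C(C)=C2C[C@@H]1C(C)(C)O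
F9 | step 10 | (1R,7S,8R,10S)-11-hydroxy-8-propanoyloxyguai-4-en-3-one | CCC(=O)O[C@@H]1C[C@H](C)[C@H]2CC(=O)C(C)=C2C[C@@H]1C(C)(C)O
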